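## Analysis of the target

The target 20 is a diaryl ether: two benzene rings joined through one oxygen, with no further ring. Ring A is a methyl benzoate with the ester on C1, a prenyloxy group on C2, a methyl on C4 and the bridging oxygen on C6. Ring B carries the bridging oxygen on C1', CH2OH on C2', OMe on C4' and a second prenyloxy group on C6'. There is no stereocentre and no stereogenic double bond, so stereochemistry only appears in transient intermediates and must merely be erased. The sensitive groups are the two aryl prenyl ethers (strong or hot acid, Claisen rearrangement on strong heating, hydride-abstracting oxidants, hydrogenation) and the benzylic alcohol, which lies within reach of the ester and can transesterify to an eight-membered lactone under base. The difficulty is the bridging oxygen: both of its aryl carbons have two ortho substituents, so direct C–O coupling of two arenes is unattractive. In addition, ring B has three differently substituted oxygens in a 1,2,3,5-pattern that must be told apart. The strategy rests on one feature: C1' bears the ether oxygen, and the ester carbon on C1 of ring A is ortho to that same oxygen. The ether oxygen, C1' and the ester carbon can therefore be O1, C2 and C3 of a benzofuran-3(2H)-one in which C1' is a spiro carbon. Ring B is built on that carbon, and cleavage of the C3–C1' bond then releases the ester and the diaryl ether together.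

## Retrosynthetic reasoning

**O–Si bond.** The target 20 is traced back to its silyl ether 19. The benzylic oxygen stays masked until the very end because every earlier basic step (methoxide, carbonate) would let a free CH2OH attack the ester. The forward step must release the alcohol without creating a free alkoxide.

**C6'–O prenyl bond.** Cutting the prenyl group from 19 gives phenol 18 and prenyl bromide 2. The ring B prenyl ether is introduced late because the C6' oxygen is a ketone oxygen for most of the route. The forward step is a plain phenol alkylation.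

**C3–C1' bond (retro-direction: a bond is added).** Rather than cutting the hindered aryl–O bond of 18, the ester carbon is reconnected to C1', which leads to the spiro cyclohexa-2',4'-dien-6'-one 17. In the forward direction methoxide attacks the benzofuranone ketone and C1' leaves as a dienolate that is the aromatic phenoxide of ring B. One operation thus delivers the methyl ester, the aromatic ring B, the free C6' oxygen and the diaryl ether, and the ether oxygen never has to be attached to a crowded arene.

**C2'=C3' unsaturation.** The dienone 17 is traced back through the silyl dienol ether 16 to the spiro enone 15, which has C2' and C3' saturated. The forward sequence must remove two hydrogens without strong base. A free dienolate of 15 could fragment by retro-Michael cleavage of the C1'–C2' bond to a stabilized β-diketonate, so neutral silylation followed by hydride abstraction with a quinone is planned.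

**C1'–C6' and C2'–C3' bonds (key disconnection).** Both bonds of ring B that do not belong to the dienophile are cut at once, which gives the exocyclic enone 11 and the doubly oxygenated diene 13. This cut is chosen because the diene already carries the C4' methoxy group and the C6' oxygen at the right carbons. The oxygen pattern of ring B therefore follows from the regiochemistry of one cycloaddition instead of from selective protection of a polyphenol. The forward reaction must join the CH2 terminus of 13 to the exocyclic carbon of 11 and the acetal carbon to C1'.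

**Exocyclic C=C bond.** The alkylidene unit of 11 is cut to benzofuranone 8 and silyloxyacetaldehyde 9, an aldol condensation in the forward sense. The aldehyde brings C2' and the protected CH2OH.

**Benzofuranone C2–C3 bond and the two ring A ethers.** Compound 8 comes from keto ester 6 by loss of the ester group. Keto ester 6 comes from diester 5 by cutting the C2–C3 bond (Dieckmann condensation). Diester 5 comes from salicylate 3 and methyl bromoacetate 4, and 3 comes from the symmetrical diol 1 and 2. Starting from 1 places the methyl group, the future ester carbon and both oxygens of ring A correctly from the outset. Because 1 is symmetrical, mono-prenylation needs no regiocontrol.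

**Diene.** Compound 13 is the silyl ketene acetal of the commercial ester 12, obtained by γ-deprotonation and O-silylation.

## Alternatives that were turned down

**Alternative 1:** Ring A is disconnected at C1–C6 and C4–C5. In the forward key step the pyrone methyl 4-(methoxymethoxy)-6-methyl-2-oxo-2H-pyran-3-carboxylate A1 would add the aryl ethynyl ether A2 across C3 and C6. Decarboxylative aromatization would then give the protected diaryl ether A3.
- In its favour: the route is convergent, the polarization of both partners fixes the ring A pattern, and all intermediates are robust arenes with no oxidation-level adjustment. On convergence and robustness it is stronger than the chosen route.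
- Against it: A2 is the ethynyl ether of a phenol with two ortho substituents, and the ring B arene with three differentiated oxygens must first be made in a separate multistep sequence. The donor at C4 and the methyl at C6 of A1 lower its reactivity, so forcing temperatures are expected. Both prenyl sites must travel as MOM ethers, which adds an acidic deprotection and a double prenylation after the key step.
- Comparison: the chosen strategy is shorter. It obtains ring B with its oxygen pattern from a four-carbon diene in one step and needs no protecting group on either phenolic oxygen.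

**Alternative 2:** Ring A is disconnected at C1–C2 and C5–C6. The vinylketene acetal A4 would add to the methyl 3-aryloxypropiolate A5 and aromatize by elimination of its methoxy group to the salicylate A6.
- In its favour: A6 is only two steps from the target (prenylation, desilylation), and the end game avoids dienone chemistry entirely. On the steps after the key step it is as short as or shorter than the chosen route, and cleaner.
- Against it: A5 is a push–pull alkyne whose aryloxy donor opposes the ester, and A4 lacks a 3-oxygen substituent, so the cycloaddition pairs a weakened dienophile with a moderately nucleophilic diene. It would need temperatures at which the aryl prenyl ether of A5 can undergo Claisen rearrangement. A5 must also be made from a hindered ring B phenol that already has its oxygens differentiated, which moves the real problem into the preparation of that building block.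
- Comparison: the chosen strategy solves the ring B substitution pattern and the crowded ether linkage together and uses a highly activated diene at moderate temperature.

**Alternative 3:** Ring B is disconnected at C1'–C2' and C5'–C6'. The enolate of keto ester 6 (an intermediate of the chosen route) would add to the enone A7, and the methyl ketone enolate would then close onto the ester to give the spiro cyclohexane-1,3-dione A8.
- In its favour: it uses only robust enolate chemistry, needs neither the decarboxylation nor the moisture-sensitive diene, and the Claisen closure is driven by deprotonation of the enolizable 1,3-dione. It reaches the spiro skeleton in fewer steps than the chosen route. On step count and reagent robustness it is as strong or stronger.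
- Against it: A8 has two carbonyl groups that must be told apart. Only the enol ether at C4' leads to the target, whereas the C6' enol ether would give after aromatization a ring B with hydroxyl and methoxy exchanged. The conjugate addition must also form a quaternary carbon next to a branched β-carbon and is reversible.
- Comparison: the chosen strategy carries the methoxy group in on the diene carbon that becomes C4', so the oxygen pattern is not left to a selectivity between two similar carbonyls. Because Alternative 3 shares compound 6 and converges on compound 15, it is kept as the fallback for the key step.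

Key step: step 7

Remark 1: methyl 2,6-dihydroxy-4-methylbenzoate (1) and {[tert-butyl(diphenyl)silyl]oxy}acetaldehyde (9) are taken as catalogue compounds.
Remark 2: in all spiro intermediates ring B keeps the locants C1'–C6' of the target. These intermediates are racemic, and their stereocentres disappear in steps 9 and 10. "Prenyl" means 3-methylbut-2-en-1-yl and "TBDPS" means tert-butyl(diphenyl)silyl.

## Route

Step 1
Reactants: 1 methyl 2,6-dihydroxy-4-methylbenzoate; 2 1-bromo-3-methylbut-2-ene (prenyl bromide)
Product: 3 methyl 2-hydroxy-4-methyl-6-(prenyloxy)benzoate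
Conditions: 2 (1.05 equiv), K2CO3, acetone, reflux
Reagents that add atoms: none
Why: Williamson ether synthesis; the two hydroxyls of 1 are equivalent, so only one mono-ether can form, and the remaining hydroxyl is held in a hydrogen bond to the ester carbonyl and reacts more slowly, which favours mono-alkylation.

Step 2
Reactants: 3 methyl 2-hydroxy-4-methyl-6-(prenyloxy)benzoate; 4 methyl bromoacetate
Product: 5 methyl 2-(2-methoxy-2-oxoethoxy)-4-methyl-6-(prenyloxy)benzoate
Conditions: K2CO3, DMF, 60 °C
Reagents that add atoms: none
Why: Williamson O-alkylation of the chelated phenol with a reactive α-halo ester in a dipolar aprotic solvent; both esters and the prenyl ether are inert to carbonate.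

Step 3
Reactants: 5 methyl 2-(2-methoxy-2-oxoethoxy)-4-methyl-6-(prenyloxy)benzoate
Product: 6 methyl 3-hydroxy-6-methyl-4-(prenyloxy)-1-benzofuran-2-carboxylate (enol form of the 3-oxo-2,3-dihydro ester)
Conditions: KOt-Bu, THF, 0 °C to rt; then AcOH
Reagents that add atoms: none
Why: Dieckmann condensation; the aryloxyacetate enolate attacks the neighbouring aryl ester in a five-membered ring closure, the only possible mode because the benzoate has no α-hydrogen, and the product is drawn out of the equilibrium as its stabilized enolate.

Step 4
Reactants: 6 methyl 3-hydroxy-6-methyl-4-(prenyloxy)-1-benzofuran-2-carboxylate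
Product: 8 6-methyl-4-(prenyloxy)-1-benzofuran-3(2H)-one, via keto acid 7 (not isolated)
Conditions: NaOH, MeOH/H2O, 70 °C, Ar; then 1 M HCl, 0 °C to rt
Reagents that add atoms: none
Why: Saponification under base, to which the prenyl ether is inert, followed by protonation to the β-keto acid 7, which should lose CO2 through its keto tautomer near room temperature; the acid contact is cold, dilute and short so that the prenyl ether is spared.

Step 5
Reactants: 8 6-methyl-4-(prenyloxy)-1-benzofuran-3(2H)-one; 9 {[tert-butyl(diphenyl)silyl]oxy}acetaldehyde
Product: 11 (2Z)-2-[2-(TBDPS-oxy)ethylidene]-6-methyl-4-(prenyloxy)-1-benzofuran-3(2H)-one, via aldol adduct 10 (not isolated)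
Conditions: 9 (1.5 equiv), neutral Al2O3 (activity grade 1), CH2Cl2, rt
Reagents that add atoms: none
Why: Aldol condensation of the acidic C2 methylene of a benzofuran-3-one with an aldehyde on alumina, the method used for aurones; dehydration is driven by conjugation, and the Z isomer (side chain syn to the ring oxygen, away from the C3 carbonyl) is the thermodynamic one.

Step 6
Reactants: 12 methyl (2E)-3-methoxybut-2-enoate
Product: 13 (1Z)-1,3-dimethoxy-1-[(trimethylsilyl)oxy]buta-1,3-diene
Conditions: LiN(i-Pr)2 (commercial solution), THF, −78 °C; Me3SiCl, −78 °C to rt; distillation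
Reagents that add atoms: chlorotrimethylsilane, C[Si](C)(C)Cl
Why: γ-Deprotonation of the methyl group cis to the ester gives the lithium dienolate, which is silylated on oxygen to the silyl ketene acetal, a known preparation of 1-alkoxy-1-silyloxydienes; the ketene acetal geometry is immaterial because that carbon becomes the C6' ketone.

Step 7
Reactants: 11 (2Z)-2-[2-(TBDPS-oxy)ethylidene]-6-methyl-4-(prenyloxy)-1-benzofuran-3(2H)-one; 13 (1Z)-1,3-dimethoxy-1-[(trimethylsilyl)oxy]buta-1,3-diene
Product: 15 2'-(TBDPS-oxymethyl)-4'-methoxy-6-methyl-4-(prenyloxy)-3H-spiro[1-benzofuran-2,1'-cyclohex-4'-ene]-3,6'-dione, via silyl ketal cycloadduct 14 (not isolated)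
Conditions: 13 (3 equiv), toluene, 110 °C, sealed tube; then 0.1 M HCl, THF, 0 °C
Reagents that add atoms: none
Why: This is a Diels–Alder reaction of normal electron demand between the HOMO of the doubly oxygenated diene 13 and the LUMO of the exocyclic enone 11, expected to be concerted but strongly asynchronous, with the C2'–C3' bond leading and the C1'–C6' bond following. The closest known reaction type is the cycloaddition of oxygenated silyloxydienes to 2-alkylidenebenzofuran-3-ones and related exocyclic α-alkylidene ketones, which gives spiro cyclohexenones of the grisan type. Ring B closes as a six-membered carbocycle by an intermolecular (4+2) cycloaddition in which both new bonds are made to the same face of the exocyclic double bond, and C1' becomes the spiro atom. In the first adduct 14 the stereocentres C1' and C2' are set relative to each other by suprafacial addition to the Z alkene (silyloxymethyl group cis to the ring oxygen), while the ketal carbon C6' is uncontrolled. The compound forms as a racemate, and none of this matters because C6' becomes a carbonyl on hydrolysis and C1' and C2' become sp2 in steps 9 and 10. The step needs regioselectivity: the CH2 terminus of 13 must bond to the exocyclic β-carbon of the enone and the acetal carbon to C1'. This is secured by the match between the largest HOMO coefficient of the diene (the CH2 terminus, pushed by both oxygens) and the largest LUMO coefficient of the enone (the β-carbon). It also needs periselectivity over the hetero-cycloaddition in which the s-cis enone acts as an oxadiene, which the unhindered and most nucleophilic diene terminus should favour. Dilute acid then collapses the mixed silyl methyl ketal to the C6' ketone and leaves the C4' methyl enol ether as part of a stable vinylogous ester.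

Step 8
Reactants: 15 2'-(TBDPS-oxymethyl)-4'-methoxy-6-methyl-4-(prenyloxy)-3H-spiro[1-benzofuran-2,1'-cyclohex-4'-ene]-3,6'-dione
Product: 16 6'-{[tert-butyl(dimethyl)silyl]oxy}-2'-(TBDPS-oxymethyl)-4'-methoxy-6-methyl-4-(prenyloxy)-3H-spiro[1-benzofuran-2,1'-cyclohexa-3',5'-dien]-3-one
Conditions: t-BuMe2SiOTf, Et3N, CH2Cl2, 0 °C; cold NaHCO3 work-up, used crude
Reagents that add atoms: tert-butyldimethylsilyl trifluoromethanesulfonate, CC(C)(C)[Si](C)(C)OS(=O)(=O)C(F)(F)F
Why: Soft enolization; O-silylation of the vinylogous ester carbonyl gives a dialkoxyallyl cation that can only lose a proton from C3' because C1' is quaternary, so the silyl dienol ether forms without a free dienolate, which could fragment by retro-Michael cleavage of the C1'–C2' bond.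

Step 9
Reactants: 16 6'-{[tert-butyl(dimethyl)silyl]oxy}-2'-(TBDPS-oxymethyl)-4'-methoxy-6-methyl-4-(prenyloxy)-3H-spiro[1-benzofuran-2,1'-cyclohexa-3',5'-dien]-3-one
Product: 17 2'-(TBDPS-oxymethyl)-4'-methoxy-6-methyl-4-(prenyloxy)-3H-spiro[1-benzofuran-2,1'-cyclohexa-2',4'-diene]-3,6'-dione
Conditions: DDQ (1.1 equiv), 2,4,6-collidine, CH2Cl2, 0 °C; pH 7 buffer; used without storage
Reagents that add atoms: none
Why: Quinone dehydrogenation of a dienol ether to the linearly conjugated dienone, a known reaction type; hydride is abstracted from the only sp3 C–H of ring B (C2'–H, allylic) to give a cation stabilized by both oxygens, and loss of the silyl group leaves the 2',4'-dien-6'-one, while the far less electron-rich aryl prenyl ethers should be spared at 0 °C.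

Step 10
Reactants: 17 2'-(TBDPS-oxymethyl)-4'-methoxy-6-methyl-4-(prenyloxy)-3H-spiro[1-benzofuran-2,1'-cyclohexa-2',4'-diene]-3,6'-dione
Product: 18 methyl 2-[2-(TBDPS-oxymethyl)-6-hydroxy-4-methoxyphenoxy]-4-methyl-6-(prenyloxy)benzoate
Conditions: NaOMe (1.2 equiv), MeOH/THF, 0 °C; then AcOH
Reagents that add atoms: sodium methoxide, [Na+].[O-]C
Why: Retro-Claisen fragmentation; methoxide adds to the strained aryl ketone C3 and the tetrahedral intermediate expels C1' as the dienolate of the cyclohexadienone, which is the aromatic phenoxide of ring B, as in the known opening of spirodienone benzofuranones to diaryl ethers; additions of methoxide at other positions are reversible, whereas this path is made irreversible by aromatization and turns C3 into the methyl ester.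

Step 11
Reactants: 18 methyl 2-[2-(TBDPS-oxymethyl)-6-hydroxy-4-methoxyphenoxy]-4-methyl-6-(prenyloxy)benzoate; 2 1-bromo-3-methylbut-2-ene (prenyl bromide)
Product: 19 methyl 2-[2-(TBDPS-oxymethyl)-4-methoxy-6-(prenyloxy)phenoxy]-4-methyl-6-(prenyloxy)benzoate
Conditions: K2CO3, DMF, rt
Reagents that add atoms: none
Why: Williamson O-alkylation of the only free phenol; the benzylic oxygen is still silylated, so no alkoxide can attack the ester.

Step 12
Reactants: 19 methyl 2-[2-(TBDPS-oxymethyl)-4-methoxy-6-(prenyloxy)phenoxy]-4-methyl-6-(prenyloxy)benzoate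
Product: 20 methyl 2-[2-(hydroxymethyl)-4-methoxy-6-(prenyloxy)phenoxy]-4-methyl-6-(prenyloxy)benzoate (target)
Conditions: Bu4NF, AcOH (1:1), THF, 0 °C to rt
Reagents that add atoms: none
Why: Fluoride cleavage of the primary silyl ether; acetic acid keeps the liberated benzylic alkoxide protonated so that it does not transesterify with the neighbouring methyl ester, and the prenyl ethers and the ester are inert.

## Compound list

1 | methyl 2,6-dihydroxy-4-methylbenzoate | COC(=O)c1c(O)cc(C)cc1O | starting material
2 | 1-bromo-3-methylbut-2-ene (prenyl bromide) | CC(C)=CCBr | starting material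
3 | methyl 2-hydroxy-4-methyl-6-[(3-methylbut-2-en-1-yl)oxy]benzoate | COC(=O)c1c(O)cc(C)cc1OCC=C(C)C | intermediate
4 | methyl bromoacetate | COC(=O)CBr | starting material
5 | methyl 2-(2-methoxy-2-oxoethoxy)-4-methyl-6-[(3-methylbut-2-en-1-yl)oxy]benzoate | COC(=O)COc1cc(C)cc(OCC=C(C)C)c1C(=O)OC | intermediate
6 | methyl 3-hydroxy-6-methyl-4-[(3-methylbut-2-en-1-yl)oxy]-1-benzofuran-2-carboxylate | COC(=O)c1oc2cc(C)cc(OCC=C(C)C)c2c1O | intermediate
7 | 3-hydroxy-6-methyl-4-[(3-methylbut-2-en-1-yl)oxy]-1-benzofuran-2-carboxylic acid (not isolated) | OC(=O)c1oc2cc(C)cc(OCC=C(C)C)c2c1O | intermediate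
8 | 6-methyl-4-[(3-methylbut-2-en-1-yl)oxy]-1-benzofuran-3(2H)-one | Cc1cc(OCC=C(C)C)c2C(=O)COc2c1 | intermediate
9 | {[tert-butyl(diphenyl)silyl]oxy}acetaldehyde | O=CCO[Si](c1ccccc1)(c1ccccc1)C(C)(C)C | starting material
10 | 2-(2-{[tert-butyl(diphenyl)silyl]oxy}-1-hydroxyethyl)-6-methyl-4-[(3-methylbut-2-en-1-yl)oxy]-1-benzofuran-3(2H)-one, mixture of diastereomers (not isolated) | Cc1cc(OCC=C(C)C)c2C(=O)C(C(O)CO[Si](c3ccccc3)(c3ccccc3)C(C)(C)C)Oc2c1 | intermediate
11 | (2Z)-2-(2-{[tert-butyl(diphenyl)silyl]oxy}ethylidene)-6-methyl-4-[(3-methylbut-2-en-1-yl)oxy]-1-benzofuran-3(2H)-one | Cc1cc(OCC=C(C)C)c2C(=O)/C(=C/CO[Si](c3ccccc3)(c3ccccc3)C(C)(C)C)Oc2c1 | intermediate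
12 | methyl (2E)-3-methoxybut-2-enoate | CO/C(C)=C/C(=O)OC | starting material
13 | (1Z)-1,3-dimethoxy-1-[(trimethylsilyl)oxy]buta-1,3-diene | C=C(OC)/C=C(/OC)O[Si](C)(C)C | intermediate
14 | 2'-({[tert-butyl(diphenyl)silyl]oxy}methyl)-4',6'-dimethoxy-6-methyl-4-[(3-methylbut-2-en-1-yl)oxy]-6'-[(trimethylsilyl)oxy]-3H-spiro[1-benzofuran-2,1'-cyclohex-4'-en]-3-one, racemic, silyloxymethyl cis to the ring oxygen, C6' unassigned (not isolated) | Cc1cc(OCC=C(C)C)c2C(=O)C3(Oc2c1)C(CO[Si](c4ccccc4)(c4ccccc4)C(C)(C)C)CC(OC)=CC3(OC)O[Si](C)(C)C | intermediate
15 | 2'-({[tert-butyl(diphenyl)silyl]oxy}methyl)-4'-methoxy-6-methyl-4-[(3-methylbut-2-en-1-yl)oxy]-3H-spiro[1-benzofuran-2,1'-cyclohex-4'-ene]-3,6'-dione, racemic, silyloxymethyl expected cis to the ring oxygen, any stereoisomer serves | Cc1cc(OCC=C(C)C)c2C(=O)C3(Oc2c1)C(CO[Si](c4ccccc4)(c4ccccc4)C(C)(C)C)CC(OC)=CC3=O | intermediate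
16 | 6'-{[tert-butyl(dimethyl)silyl]oxy}-2'-({[tert-butyl(diphenyl)silyl]oxy}methyl)-4'-methoxy-6-methyl-4-[(3-methylbut-2-en-1-yl)oxy]-3H-spiro[1-benzofuran-2,1'-cyclohexa-3',5'-dien]-3-one, racemic | Cc1cc(OCC=C(C)C)c2C(=O)C3(Oc2c1)C(CO[Si](c4ccccc4)(c4ccccc4)C(C)(C)C)C=C(OC)C=C3O[Si](C)(C)C(C)(C)C | intermediate
17 | 2'-({[tert-butyl(diphenyl)silyl]oxy}methyl)-4'-methoxy-6-methyl-4-[(3-methylbut-2-en-1-yl)oxy]-3H-spiro[1-benzofuran-2,1'-cyclohexa-2',4'-diene]-3,6'-dione, racemic at the spiro carbon | Cc1cc(OCC=C(C)C)c2C(=O)C3(Oc2c1)C(CO[Si](c4ccccc4)(c4ccccc4)C(C)(C)C)=CC(OC)=CC3=O | intermediate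
18 | methyl 2-[2-({[tert-butyl(diphenyl)silyl]oxy}methyl)-6-hydroxy-4-methoxyphenoxy]-4-methyl-6-[(3-methylbut-2-en-1-yl)oxy]benzoate | COC(=O)c1c(OCC=C(C)C)cc(C)cc1Oc1c(CO[Si](c2ccccc2)(c2ccccc2)C(C)(C)C)cc(OC)cc1O | intermediate
19 | methyl 2-{2-({[tert-butyl(diphenyl)silyl]oxy}methyl)-4-methoxy-6-[(3-methylbut-2-en-1-yl)oxy]phenoxy}-4-methyl-6-[(3-methylbut-2-en-1-yl)oxy]benzoate | COC(=O)c1c(OCC=C(C)C)cc(C)cc1Oc1c(CO[Si](c2ccccc2)(c2ccccc2)C(C)(C)C)cc(OC)cc1OCC=C(C)C | intermediate
20 | methyl 2-{2-(hydroxymethyl)-4-methoxy-6-[(3-methylbut-2-en-1-yl)oxy]phenoxy}-4-methyl-6-[(3-methylbut-2-en-1-yl)oxy]benzoate | COC(=O)c1c(OCC=C(C)C)cc(C)cc1Oc1c(CO)cc(OC)cc1OCC=C(C)C | target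

## Step count and least certain steps

Total: 12 steps. Longest linear sequence: 11 steps (steps 1 to 5 and 7 to 12, from compound 1); the diene branch is one step (step 6).

**Step 7 (key step).** The cycloaddition may be too slow on a trisubstituted enone whose α-oxygen and electron-rich aryl ketone lower its electrophilicity. The sensitive diene would then decompose thermally before it adds. The enone could also divert into a hetero-cycloaddition through its carbonyl oxygen. Fallback, setting out from 6 and 9 and returning at 15:
- Aldehyde 9 is converted by a Wittig reaction with 1-(triphenyl-λ5-phosphanylidene)propan-2-one (CH2Cl2, rt) into (3E)-5-{[tert-butyl(diphenyl)silyl]oxy}pent-3-en-2-one F1, which is the same compound as A7.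
- The enolized keto ester 6 is added to F1 in a Michael reaction (catalytic KOt-Bu, THF, 0 °C). This gives methyl 2-(1-{[tert-butyl(diphenyl)silyl]oxy}-4-oxopentan-2-yl)-6-methyl-4-[(3-methylbut-2-en-1-yl)oxy]-3-oxo-2,3-dihydro-1-benzofuran-2-carboxylate F2.
- The methyl ketone enolate of F2 (KOt-Bu, 1.2 equiv, THF, rt; then AcOH) closes ring B by Claisen condensation onto the ester. The product is 2'-({[tert-butyl(diphenyl)silyl]oxy}methyl)-6-methyl-4-[(3-methylbut-2-en-1-yl)oxy]-3H-spiro[1-benzofuran-2,1'-cyclohexane]-3,4',6'-trione F3, identical with A8. The closure is driven by deprotonation of the enolizable 1,3-dione.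
- Acid-catalysed enol ether formation (MeOH, HC(OMe)3, catalytic TsOH, rt) should take place at the C4' carbonyl, which is remote from the quaternary carbon, and so returns to 15.

**Step 9.** Hydride abstraction may not occur at C2'–H. The quinone could instead add at a ring carbon without elimination, simply desilylate the dienol ether back to 15, or attack the allylic CH2–O of a prenyl ether. The cross-conjugation-free dienone formed may also dimerize by cycloaddition if concentrated or stored. Fallback, setting out from 16 and returning at 17:
- PhSeCl (CH2Cl2, −78 °C) attacks the dienol ether at its doubly activated terminus C3'. This gives 2'-({[tert-butyl(diphenyl)silyl]oxy}methyl)-4'-methoxy-6-methyl-4-[(3-methylbut-2-en-1-yl)oxy]-3'-(phenylselanyl)-3H-spiro[1-benzofuran-2,1'-cyclohex-4'-ene]-3,6'-dione F4.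
- Oxidation with mCPBA (1.0 equiv, −78 °C, faster at selenium than at the prenyl alkenes) gives the corresponding selenoxide F5.
- On warming with i-Pr2NH, F5 undergoes syn elimination with C2'–H, the only β-hydrogen, and gives 17.

**Step 5.** The alkylidene product is a reactive Michael acceptor, so a second molecule of 8 may add to it. The enolizable aldehyde may also self-condense on the alumina. Fallback, setting out from 8 and 9 and returning at 11:
- The lithium enolate of 8 (LiN(SiMe3)2, THF, −78 °C) is treated with 9, and the aldol 10 is isolated.
- Aldol 10 is converted with MsCl and Et3N (CH2Cl2, 0 °C) into 2-{[tert-butyl(diphenyl)silyl]oxy}-1-{6-methyl-4-[(3-methylbut-2-en-1-yl)oxy]-3-oxo-2,3-dihydro-1-benzofuran-2-yl}ethyl methanesulfonate F6.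
- Elimination with DBU by an E1cB pathway gives 11.

**Step 4.** The enolized ester may hydrolyse sluggishly. If the acidification has to be forced (warmer or stronger acid) to complete decarboxylation, acid-induced cleavage or cyclization of the aryl prenyl ether becomes likely. Fallback, setting out from 1 and 4 and returning at 8, with the prenyl group introduced only after the acidic step:
- Mono-alkylation of 1 with 4 (K2CO3, acetone) gives methyl 2-hydroxy-6-(2-methoxy-2-oxoethoxy)-4-methylbenzoate F7.
- Dieckmann condensation (KOt-Bu, 2.2 equiv, THF) gives methyl 3,4-dihydroxy-6-methyl-1-benzofuran-2-carboxylate F8.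
- Refluxing aqueous HCl hydrolyses and decarboxylates F8 to 4-hydroxy-6-methyl-1-benzofuran-3(2H)-one F9.
- Mitsunobu etherification of the phenol of F9 with 3-methylbut-2-en-1-ol (PPh3, diisopropyl azodicarboxylate, THF) gives 8.

**Step 12.** If buffering is insufficient, the liberated benzylic alkoxide may attack the ester on ring A with loss of methoxide and closure of an eight-membered lactone. Fallback, setting out from 19 and returning at 20:
- The cyclization is accepted or driven to completion with unbuffered Bu4NF (THF, rt). This gives 9-methoxy-2-methyl-4,11-bis[(3-methylbut-2-en-1-yl)oxy]-5H,7H-dibenzo[b,g][1,5]dioxocin-5-one F10.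
- Methanolysis of this medium-ring lactone (K2CO3, MeOH, rt) should favour the open hydroxy methyl ester by strain release and mass action and gives 20.

## Further compounds

F1 | step 7 | (3E)-5-{[tert-butyl(diphenyl)silyl]oxy}pent-3-en-2-one | CC(=O)/C=C/CO[Si](c1ccccc1)(c1ccccc1)C(C)(C)C
F2 | step 7 | methyl 2-(1-{[tert-butyl(diphenyl)silyl]oxy}-4-oxopentan-2-yl)-6-methyl-4-[(3-methylbut-2-en-1-yl)oxy]-3-oxo-2,3-dihydro-1-benzofuran-2-carboxylate | COC(=O)C1(Oc2cc(C)cc(OCC=C(C)C)c2C1=O)C(CO[Si](c3ccccc3)(c3ccccc3)C(C)(C)C)CC(C)=O
F3 | step 7 | 2'-({[tert-butyl(diphenyl)silyl]oxy}methyl)-6-methyl-4-[(3-methylbut-2-en-1-yl)oxy]-3H-spiro[1-benzofuran-2,1'-cyclohexane]-3,4',6'-trione | Cc1cc(OCC=C(C)C)c2C(=O)C3(Oc2c1)C(CO[Si](c4ccccc4)(c4ccccc4)C(C)(C)C)CC(=O)CC3=O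
F4 | step 9 | 2'-({[tert-butyl(diphenyl)silyl]oxy}methyl)-4'-methoxy-6-methyl-4-[(3-methylbut-2-en-1-yl)oxy]-3'-(phenylselanyl)-3H-spiro[1-benzofuran-2,1'-cyclohex-4'-ene]-3,6'-dione | Cc1cc(OCC=C(C)C)c2C(=O)C3(Oc2c1)C(CO[Si](c4ccccc4)(c4ccccc4)C(C)(C)C)C([Se]c4ccccc4)C(OC)=CC3=O
F5 | step 9 | selenoxide of F4, 3'-(benzeneseleninyl) compound | Cc1cc(OCC=C(C)C)c2C(=O)C3(Oc2c1)C(CO[Si](c4ccccc4)(c4ccccc4)C(C)(C)C)C([Se](=O)c4ccccc4)C(OC)=CC3=O
F6 | step 5 | 2-{[tert-butyl(diphenyl)silyl]oxy}-1-{6-methyl-4-[(3-methylbut-2-en-1-yl)oxy]-3-oxo-2,3-dihydro-1-benzofuran-2-yl}ethyl methanesulfonate | Cc1cc(OCC=C(C)C)c2C(=O)C(C(CO[Si](c3ccccc3)(c3ccccc3)C(C)(C)C)OS(C)(=O)=O)Oc2c1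
F7 | step 4 | methyl 2-hydroxy-6-(2-methoxy-2-oxoethoxy)-4-methylbenzoate | COC(=O)COc1cc(C)cc(O)c1C(=O)OC
F8 | step 4 | methyl 3,4-dihydroxy-6-methyl-1-benzofuran-2-carboxylate | COC(=O)c1oc2cc(C)cc(O)c2c1O
F9 | step 4 | 4-hydroxy-6-methyl-1-benzofuran-3(2H)-one | Cc1cc(O)c2C(=O)COc2c1
F10 | step 12 | 9-methoxy-2-methyl-4,11-bis[(3-methylbut-2-en-1-yl)oxy]-5H,7H-dibenzo[b,g][1,5]dioxocin-5-one | O=C1OCc2cc(OC)cc(OCC=C(C)C)c2Oc2cc(C)cc(OCC=C(C)C)c12
A1 | alternative 1 | methyl 4-(methoxymethoxy)-6-methyl-2-oxo-2H-pyran-3-carboxylate | COC(=O)C1=C(OCOC)C=C(C)OC1=O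
A2 | alternative 1 | tert-butyl{[2-(ethynyloxy)-5-methoxy-3-(methoxymethoxy)phenyl]methoxy}dimethylsilane | C#COc1c(CO[Si](C)(C)C(C)(C)C)cc(OC)cc1OCOC
A3 | alternative 1 | methyl 2-[2-({[tert-butyl(dimethyl)silyl]oxy}methyl)-4-methoxy-6-(methoxymethoxy)phenoxy]-6-(methoxymethoxy)-4-methylbenzoate | COC(=O)c1c(OCOC)cc(C)cc1Oc1c(CO[Si](C)(C)C(C)(C)C)cc(OC)cc1OCOC
A4 | alternative 2 | 1-methoxy-3-methyl-1-[(trimethylsilyl)oxy]buta-1,3-diene (ketene acetal geometry not defined) | C=C(C)C=C(OC)O[Si](C)(C)C
A5 | alternative 2 | methyl 3-{2-({[tert-butyl(dimethyl)silyl]oxy}methyl)-4-methoxy-6-[(3-methylbut-2-en-1-yl)oxy]phenoxy}prop-2-ynoate | COC(=O)C#COc1c(CO[Si](C)(C)C(C)(C)C)cc(OC)cc1OCC=C(C)C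
A6 | alternative 2 | methyl 2-{2-({[tert-butyl(dimethyl)silyl]oxy}methyl)-4-methoxy-6-[(3-methylbut-2-en-1-yl)oxy]phenoxy}-6-hydroxy-4-methylbenzoate | COC(=O)c1c(O)cc(C)cc1Oc1c(CO[Si](C)(C)C(C)(C)C)cc(OC)cc1OCC=C(C)C
A7 | alternative 3 | (3E)-5-{[tert-butyl(diphenyl)silyl]oxy}pent-3-en-2-one | CC(=O)/C=C/CO[Si](c1ccccc1)(c1ccccc1)C(C)(C)C
A8 | alternative 3 | 2'-({[tert-butyl(diphenyl)silyl]oxy}methyl)-6-methyl-4-[(3-methylbut-2-en-1-yl)oxy]-3H-spiro[1-benzofuran-2,1'-cyclohexane]-3,4',6'-trione | Cc1cc(OCC=C(C)C)c2C(=O)C3(Oc2c1)C(CO[Si](c4ccccc4)(c4ccccc4)C(C)(C)C)CC(=O)CC3=O
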